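**Strategy.** Ring B (C5–C10) carries the C5 methyl and the C7 isopropenyl group cis and 1,3 to each other, the m-menthane pattern latent in (+)-3-carene (carene C3 methyl = C5 methyl, C1 = C7, CMe2 bridge = C11–C13). Ring A is therefore cut at C4–C5 and C1–C10. The C1–C2–C3(O)–C4(Me) unit is a 2-silyloxydiene that adds across the C5=C10 bond of car-3-en-5-one, anti to the bridge. One cycloaddition closes ring A, creates the C5 quaternary centre and the cis C5/C10 fusion, and delivers C3 masked as an enol silane. The cyclopropane is opened afterwards to release the side chain and C8=C9, and the acyl chain is attached last.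

Key step: step 3

Remark: eremophilane numbering is used throughout and β is the face of ring B that carries the C5 methyl group; adduct 5 is drawn as the endo (4α-methyl) isomer and carbinol 6 as the 9β-epimer, and both centres are reset in step 5.

Step 1
Reactants: 1 (+)-3-carene
Product: 2 car-3-en-5-one
Conditions: t-BuOOH (in decane), CrO3 (5 mol%), CH2Cl2, rt
Reagents that add atoms: tert-butyl hydroperoxide, CC(C)(C)OO
Why: Chromium-catalysed allylic oxidation takes the ring CH2 between the CH end of the alkene and the cyclopropane (carene C5), a known conversion of 3-carene into its β-methyl enone that leaves both cyclopropane stereocentres untouched.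

Step 2
Reactants: 3 ethyl vinyl ketone
Product: 4 (Z)-3-(tert-butyldimethylsilyloxy)penta-1,3-diene
Conditions: TBSOTf, Et3N, CH2Cl2, 0 °C
Reagents that add atoms: tert-butyldimethylsilyl trifluoromethanesulfonate, CC(C)(C)[Si](C)(C)OS(=O)(=O)C(F)(F)F
Why: Soft enolisation and O-silylation of the ethyl ketone gives the dienol silane, and the Z enol ether usual for ethyl ketones under these conditions places the methyl group trans to the vinyl group, that is outside the s-cis diene.

Step 3
Reactants: 2 car-3-en-5-one; 4 (Z)-3-(tert-butyldimethylsilyloxy)penta-1,3-diene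
Product: 5 3-(tert-butyldimethylsilyloxy)-8,11-cycloeremophil-2-en-9-one (cis-fused, 4α,5β-dimethyl, 10β-H, cyclopropane C7–C8–C11 intact)
Conditions: 4 (2 equiv), HNTf2 (10 mol%), CH2Cl2, −78 → −40 °C; Et3N quench at low temperature
Reagents that add atoms: none
Why: Triflimide protodesilylates a little diene to give TBSNTf2, which binds the C9 carbonyl of 2; the enol-silane terminus C4 of 4 then bonds to the enone β-carbon C5 and the diene CH2 (C1) closes onto the α-carbon C10 in a strongly asynchronous [4+2] cycloaddition, the silyl group ending on the C3 oxygen so that the catalyst is regenerated. The closest known reaction type is the Lewis acid (silyl triflimide or mixed aluminium halide) catalysed Diels–Alder reaction of 2-silyloxydienes with hindered β-substituted cycloalkenones, which becomes a Mukaiyama–Michael/Michael sequence at its stepwise limit. Ring A (C10–C1–C2–C3–C4–C5) closes as the six-membered ring of the cycloaddition, a 6-endo-trig Michael closure of the C9 silyl enol ether onto the silylated vinyl ketone if the bonds form one after the other. C5 and C10 are set by addition to the enone face opposite the CMe2 bridge, whose endo methyl covers the β face, and by the suprafacial course of the addition, which puts the C5 methyl and H10 cis to each other and to the C7–C11 bond; C4 follows from the endo orientation of the diene (4α-methyl) and is corrected in step 5. The step needs facial and regiochemical control, the first supplied by the bridge and the second by the polarity match between the enol-silane terminus and the enone β-carbon, whereas endo/exo selectivity is irrelevant. The enol silane in the product keeps C3 masked so that C9 can be reduced alone.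

Step 4
Reactants: 5 3-(tert-butyldimethylsilyloxy)-8,11-cycloeremophil-2-en-9-one
Product: 6 3-(tert-butyldimethylsilyloxy)-8,11-cycloeremophil-2-en-9β-ol
Conditions: LiAlH4, Et2O, −78 → 0 °C
Reagents that add atoms: none
Why: Hydride reduction converts the only free carbonyl (C9) into the cyclopropyl carbinol while C3 stays protected as its hydride-inert silyl enol ether, and the C9 configuration does not matter because C9 becomes sp2 in the next step.

Step 5
Reactants: 6 3-(tert-butyldimethylsilyloxy)-8,11-cycloeremophil-2-en-9β-ol
Product: 8 11-chloroeremophil-8-en-3-one (4β,5β-dimethyl, 7β-(2-chloropropan-2-yl), 10β-H), via 4-epi-11-chloroeremophil-8-en-3-one 7 (not isolated)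
Conditions: conc. aq. HCl, THF, 0 °C → rt, continued until C4 is equilibrated
Reagents that add atoms: hydrogen chloride, Cl
Why: Acid ionises the carbinol and the C9 cation opens the well-aligned external cyclopropane bond C8–C11 (cyclopropylcarbinyl-to-homoallyl, Julia-type rearrangement) to the tertiary C11 cation, which chloride captures to give C8=C9 with C7 untouched, while the same acid hydrolyses the enol silane and equilibrates C4 through the enol to the equatorial 4β-methyl epimer, favoured because an axial 4α-methyl would be syn-axial to C9 in the conformer fixed by the equatorial C7 substituent.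

Step 6
Reactants: 8 11-chloroeremophil-8-en-3-one
Product: 9 11-chloro-8β,9β-dihydroxyeremophilan-3-one
Conditions: OsO4 (2 mol%), NMO, acetone/H2O (10:1), 0 °C → rt; Na2SO3
Reagents that add atoms: osmium tetroxide (catalytic oxygen carrier), O=[Os](=O)(=O)=O; N-methylmorpholine N-oxide, C[N+]1([O-])CCOCC1; water, O
Why: Upjohn dihydroxylation should add to C8=C9 from the convex β face, away from the axial C4–C5 bond and ring A folded under the α face, which sets C8 and C9 as the cis-8β,9β-diol while the tertiary chloride keeps the future isopropenyl carbons out of reach of the oxidant.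

Step 7
Reactants: 9 11-chloro-8β,9β-dihydroxyeremophilan-3-one
Product: 10 11-chloro-8β,9β-(isopropylidenedioxy)eremophilan-3-one
Conditions: 2-methoxypropene, PPTS (cat.), CH2Cl2, 0 °C
Reagents that add atoms: 2-methoxypropene, C=C(C)OC
Why: Acetonide formation on the cis-diol masks the C8 hydroxyl, whose alkoxide would sit 1,3 to the tertiary chloride and could trigger Grob fragmentation of the C7–C8 bond in the basic step that follows.

Step 8
Reactants: 10 11-chloro-8β,9β-(isopropylidenedioxy)eremophilan-3-one
Product: 11 8β,9β-(isopropylidenedioxy)eremophil-11-en-3-one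
Conditions: KOtBu, t-BuOH/THF, 50 °C
Reagents that add atoms: none
Why: E2 dehydrochlorination with the bulky alkoxide should remove a methyl hydrogen in preference to the hindered ring hydrogen at C7 (Hofmann orientation), which unveils the isopropenyl group with C7 intact, and the same base holds C4 at its thermodynamic 4β configuration.

Step 9
Reactants: 11 8β,9β-(isopropylidenedioxy)eremophil-11-en-3-one
Product: 12 8β,9β-dihydroxyeremophil-11-en-3-one
Conditions: AcOH/H2O (4:1), 40 °C
Reagents that add atoms: none
Why: Mild acidic ketal hydrolysis cleaves the dioxolane much faster than it hydrates the 1,1-disubstituted alkene and returns the free diol.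

Step 10
Reactants: 12 8β,9β-dihydroxyeremophil-11-en-3-one
Product: 13 8β-hydroxy-9β-(triethylsilyloxy)eremophil-11-en-3-one
Conditions: TESCl (1.1 equiv), imidazole, DMF, −20 °C
Reagents that add atoms: chlorotriethylsilane, CC[Si](Cl)(CC)CC
Why: Sterically governed silylation should take the equatorial C9 hydroxyl in preference to the axial C8 hydroxyl, which is flanked by the isopropenyl-bearing C7 and by C9.

Step 11
Reactants: 13 8β-hydroxy-9β-(triethylsilyloxy)eremophil-11-en-3-one
Product: 14 9β-(triethylsilyloxy)eremophil-11-ene-3α,8β-diol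
Conditions: Li, NH3(l)/THF, t-BuOH (2 equiv), −78 °C; then NH4Cl
Reagents that add atoms: none
Why: Dissolving-metal reduction protonates the ketyl-derived carbanion under thermodynamic control and should give the equatorial 3α-alcohol trans to the 4β-methyl, whereas hydride reagents would be steered to the axial alcohol by the syn-axial C5 methyl; the isolated alkene and the silyl ether are inert at −78 °C.

Step 12
Reactants: 15 (R)-pent-4-en-2-ol; 16 angelic acid
Product: 18 (R)-pent-4-en-2-yl angelate, via angelic 2,4,6-trichlorobenzoic anhydride 17 (not isolated)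
Conditions: 16, 2,4,6-Cl3C6H2COCl, Et3N, toluene, rt; then 15, 80 °C (no DMAP)
Reagents that add atoms: none
Why: Yamaguchi-type mixed anhydride esterification run without a nucleophilic catalyst acylates the secondary alcohol without Z-to-E isomerisation of the angeloyl unit, and the carbinol centre is not touched (R retained).

Step 13
Reactants: 18 (R)-pent-4-en-2-yl angelate; 19 acrylic acid
Product: 20 (R,E)-5-(angeloyloxy)hex-2-enoic acid
Conditions: 19 (3 equiv), second-generation Hoveyda–Grubbs catalyst [RuCl2(H2IMes)(=CH-C6H4-2-O-i-Pr)] (5 mol%), CH2Cl2, 40 °C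
Reagents that add atoms: none
Why: Olefin cross metathesis joins the reactive terminal homoallylic alkene with the electron-poor acrylic acid to give the E enoic acid under thermodynamic control, while the trisubstituted, conjugated angelate alkene does not engage the ruthenium carbene.

Step 14
Reactants: 14 9β-(triethylsilyloxy)eremophil-11-ene-3α,8β-diol; 20 (R,E)-5-(angeloyloxy)hex-2-enoic acid
Product: 22 3α-[(R,E)-5-(angeloyloxy)hex-2-enoyloxy]-9β-(triethylsilyloxy)eremophil-11-en-8β-ol, via acyl 2,4,6-trichlorobenzoic anhydride 21 (not isolated)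
Conditions: 20, 2,4,6-Cl3C6H2COCl, Et3N, THF, 0 °C; then 14, DMAP (cat.), toluene, 0 °C → rt
Reagents that add atoms: none
Why: Yamaguchi esterification through the mixed anhydride should acylate the equatorial C3 hydroxyl only, because the axial C8 hydroxyl is shielded by the C7 isopropenyl group and the C9 silyl ether, and no stereocentre is touched.

Step 15
Reactants: 22 3α-[(R,E)-5-(angeloyloxy)hex-2-enoyloxy]-9β-(triethylsilyloxy)eremophil-11-en-8β-ol
Product: 23 3α-[(R,E)-5-(angeloyloxy)hex-2-enoyloxy]-9β-(triethylsilyloxy)eremophil-11-en-8-one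
Conditions: Dess–Martin periodinane, NaHCO3, CH2Cl2, 0 °C → rt
Reagents that add atoms: none
Why: Buffered Dess–Martin oxidation converts the hindered secondary C8 alcohol into the ketone under neutral conditions that do not enolise C7 or C9 and leave the alkenes, both esters and the silyl ether alone.

Step 16
Reactants: 23 3α-[(R,E)-5-(angeloyloxy)hex-2-enoyloxy]-9β-(triethylsilyloxy)eremophil-11-en-8-one
Product: 24 target CNP0210874.1
Conditions: HF·pyridine, pyridine, THF, 0 °C → rt
Reagents that add atoms: none
Why: Buffered fluoride-acid desilylation cleaves the secondary triethylsilyl ether under mildly acidic conditions that avoid base-induced α-ketol isomerisation, acyl migration and conjugation of the β,γ-unsaturated ketone.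

**Compound list**

1 | (+)-3-carene, (1S,6R)-3,7,7-trimethylbicyclo[4.1.0]hept-3-ene | CC1(C)[C@H]2CC(C)=CC[C@@H]12 | starting material
2 | car-3-en-5-one (4,7,7-trimethylbicyclo[4.1.0]hept-3-en-2-one, cyclopropane stereocentres as in 1) | CC1(C)[C@H]2CC(C)=CC(=O)[C@@H]12 | intermediate
3 | ethyl vinyl ketone (pent-1-en-3-one) | C=CC(=O)CC | starting material
4 | (Z)-3-(tert-butyldimethylsilyloxy)penta-1,3-diene | C/C=C(\O[Si](C)(C)C(C)(C)C)C=C | intermediate
5 | 3-(tert-butyldimethylsilyloxy)-8,11-cycloeremophil-2-en-9-one (4α,5β-dimethyl, 10β-H, β-cyclopropane) | CC1(C)[C@H]2C[C@@]3(C)[C@H](CC=C(O[Si](C)(C)C(C)(C)C)[C@H]3C)C(=O)[C@@H]12 | intermediate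
6 | 3-(tert-butyldimethylsilyloxy)-8,11-cycloeremophil-2-en-9β-ol | CC1(C)[C@H]2C[C@@]3(C)[C@H](CC=C(O[Si](C)(C)C(C)(C)C)[C@H]3C)[C@@H](O)[C@@H]12 | intermediate
7 | 4-epi-11-chloroeremophil-8-en-3-one (4α-methyl) | CC(C)(Cl)[C@H]1C[C@@]2(C)[C@H](CCC(=O)[C@H]2C)C=C1 | intermediate (not isolated)
8 | 11-chloroeremophil-8-en-3-one (4β-methyl) | CC(C)(Cl)[C@H]1C[C@@]2(C)[C@H](CCC(=O)[C@@H]2C)C=C1 | intermediate
9 | 11-chloro-8β,9β-dihydroxyeremophilan-3-one | CC(C)(Cl)[C@H]1C[C@@]2(C)[C@H](CCC(=O)[C@@H]2C)[C@@H](O)[C@H]1O | intermediate
10 | 11-chloro-8β,9β-(isopropylidenedioxy)eremophilan-3-one | CC(C)(Cl)[C@H]1C[C@@]2(C)[C@H](CCC(=O)[C@@H]2C)[C@H]3OC(C)(C)O[C@@H]13 | intermediate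
11 | 8β,9β-(isopropylidenedioxy)eremophil-11-en-3-one | C=C(C)[C@H]1C[C@@]2(C)[C@H](CCC(=O)[C@@H]2C)[C@H]3OC(C)(C)O[C@@H]13 | intermediate
12 | 8β,9β-dihydroxyeremophil-11-en-3-one | C=C(C)[C@H]1C[C@@]2(C)[C@H](CCC(=O)[C@@H]2C)[C@@H](O)[C@H]1O | intermediate
13 | 8β-hydroxy-9β-(triethylsilyloxy)eremophil-11-en-3-one | C=C(C)[C@H]1C[C@@]2(C)[C@H](CCC(=O)[C@@H]2C)[C@@H](O[Si](CC)(CC)CC)[C@H]1O | intermediate
14 | 9β-(triethylsilyloxy)eremophil-11-ene-3α,8β-diol | C=C(C)[C@H]1C[C@@]2(C)[C@H](CC[C@@H](O)[C@@H]2C)[C@@H](O[Si](CC)(CC)CC)[C@H]1O | intermediate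
15 | (R)-pent-4-en-2-ol | C=CC[C@@H](C)O | starting material
16 | angelic acid, (Z)-2-methylbut-2-enoic acid | OC(=O)/C(C)=C\C | starting material
17 | angelic 2,4,6-trichlorobenzoic anhydride | C/C=C(/C)C(=O)OC(=O)c1c(Cl)cc(Cl)cc1Cl | intermediate (not isolated)
18 | (R)-pent-4-en-2-yl angelate | C=CC[C@@H](C)OC(=O)/C(C)=C\C | intermediate
19 | acrylic acid | C=CC(=O)O | starting material
20 | (R,E)-5-(angeloyloxy)hex-2-enoic acid | OC(=O)/C=C/C[C@@H](C)OC(=O)/C(C)=C\C | intermediate
21 | (R,E)-5-(angeloyloxy)hex-2-enoic 2,4,6-trichlorobenzoic anhydride | O=C(/C=C/C[C@@H](C)OC(=O)/C(C)=C\C)OC(=O)c1c(Cl)cc(Cl)cc1Cl | intermediate (not isolated)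
22 | 3α-[(R,E)-5-(angeloyloxy)hex-2-enoyloxy]-9β-(triethylsilyloxy)eremophil-11-en-8β-ol | C=C(C)[C@H]1C[C@@]2(C)[C@H](CC[C@@H](OC(=O)/C=C/C[C@@H](C)OC(=O)/C(C)=C\C)[C@@H]2C)[C@@H](O[Si](CC)(CC)CC)[C@H]1O | intermediate
23 | 3α-[(R,E)-5-(angeloyloxy)hex-2-enoyloxy]-9β-(triethylsilyloxy)eremophil-11-en-8-one | C=C(C)[C@H]1C[C@@]2(C)[C@H](CC[C@@H](OC(=O)/C=C/C[C@@H](C)OC(=O)/C(C)=C\C)[C@@H]2C)[C@@H](O[Si](CC)(CC)CC)C1=O | intermediate
24 | CNP0210874.1, 3α-[(R,E)-5-(angeloyloxy)hex-2-enoyloxy]-9β-hydroxyeremophil-11-en-8-one | C=C(C)[C@H]1C[C@@]2(C)[C@H](CC[C@@H](OC(=O)/C=C/C[C@@H](C)OC(=O)/C(C)=C\C)[C@@H]2C)[C@@H](O)C1=O | target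

**Step count.** Total: 16 steps. Longest linear sequence: 13 steps (steps 1, 3–11, 14–16).

**Steps most likely to fail**

Step 3. The β-methyl enone may be too unreactive toward the diene, or the acid may open the conjugated cyclopropane before the first C–C bond forms. The fallback builds the same two bonds one after the other with a stronger nucleophile, setting out from 2 and returning at 5. Methyl propanoate is converted with LiN(i-Pr)2 and TBSCl into the silyl ketene acetal (E)-1-methoxy-1-(tert-butyldimethylsilyloxy)prop-1-ene F1. Being far more nucleophilic than 4, it should add to C5 of 2 anti to the bridge in an HNTf2- or TBSOTf-catalysed Mukaiyama–Michael reaction and give the C9 silyl enol ether methyl 2-[5-(tert-butyldimethylsilyloxy)-3,7,7-trimethylbicyclo[4.1.0]hept-4-en-3-yl]propanoate F2. Aminolysis with MeNH(OMe)·HCl and i-PrMgCl gives the Weinreb amide F3, and vinylmagnesium bromide then gives the vinyl ketone F4. Catalytic HNTf2 closes ring A by intramolecular Mukaiyama–Michael addition of C10 to the vinyl ketone terminus (6-endo-trig) with silyl transfer to the C3 oxygen. The product is 5 as a C4 epimer mixture, which converges in step 5.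

Step 8. Proton loss may occur from the ring carbon C7 instead of a methyl group, giving the isopropylidene isomer, or the elimination may stall. The fallback replaces E2 by substitution followed by syn-dehydration, setting out from 10 and returning at 11. Silver-assisted hydrolysis of the tertiary chloride (Ag2CO3, aqueous acetone) gives the tertiary alcohol 11-hydroxy-8β,9β-(isopropylidenedioxy)eremophilan-3-one F5. Dehydration with the Burgess reagent (methyl N-(triethylammoniosulfonyl)carbamate, toluene, 50 °C) proceeds by cyclic syn-elimination, which should favour the accessible methyl hydrogens and give 11.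

Step 14. Both hydroxyls may be acylated, or the activated acid may be damaged by base (γ-deprotonation with loss of the angelate, or migration of the double bond out of conjugation). The fallback acylates with a robust three-carbon unit and builds the chain on the ester, setting out from 14 and returning at 22. Acryloyl chloride and i-Pr2NEt in CH2Cl2 at −40 °C give the C3 acrylate 3α-acryloyloxy-9β-(triethylsilyloxy)eremophil-11-en-8β-ol F6. Cross metathesis of this acrylate with the angelate alkene 18 (second-generation Hoveyda–Grubbs catalyst, CH2Cl2, 40 °C) should give 22 with the E enoate; the hindered isopropenyl and angelate alkenes should not compete.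

Further compounds
F1 | step 3 | (E)-1-methoxy-1-(tert-butyldimethylsilyloxy)prop-1-ene | C/C=C(/O[Si](C)(C)C(C)(C)C)OC
F2 | step 3 | methyl 2-[5-(tert-butyldimethylsilyloxy)-3,7,7-trimethylbicyclo[4.1.0]hept-4-en-3-yl]propanoate (C5 set anti to the bridge, C4 epimers) | CC1(C)[C@H]2C[C@](C)(C(C)C(=O)OC)C=C(O[Si](C)(C)C(C)(C)C)[C@@H]12
F3 | step 3 | N-methoxy-N-methyl-2-[5-(tert-butyldimethylsilyloxy)-3,7,7-trimethylbicyclo[4.1.0]hept-4-en-3-yl]propanamide | CC1(C)[C@H]2C[C@](C)(C(C)C(=O)N(C)OC)C=C(O[Si](C)(C)C(C)(C)C)[C@@H]12
F4 | step 3 | 4-[5-(tert-butyldimethylsilyloxy)-3,7,7-trimethylbicyclo[4.1.0]hept-4-en-3-yl]pent-1-en-3-one | CC1(C)[C@H]2C[C@](C)(C(C)C(=O)C=C)C=C(O[Si](C)(C)C(C)(C)C)[C@@H]12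
F5 | step 8 | 11-hydroxy-8β,9β-(isopropylidenedioxy)eremophilan-3-one | CC(C)(O)[C@H]1C[C@@]2(C)[C@H](CCC(=O)[C@@H]2C)[C@H]3OC(C)(C)O[C@@H]13
F6 | step 14 | 3α-acryloyloxy-9β-(triethylsilyloxy)eremophil-11-en-8β-ol | C=C(C)[C@H]1C[C@@]2(C)[C@H](CC[C@@H](OC(=O)C=C)[C@@H]2C)[C@@H](O[Si](CC)(CC)CC)[C@H]1O
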